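The ratio of target to isomer of the product at the last reading stands at 0.309 in the red run, 0.278 in the teal run and 0.296 in the amber run.

| flask | starting material | protic impurity | remark | time |
|---|---|---|---|---|
| red | 0.050 M (fed, over 2.0 h) | 0.038 M | run made earlier; the fed solution adds 0.10 times the starting volume |  |
| teal | 0.050 M (fed, over 2.0 h) | 0.037 M | run made earlier; the fed solution adds 0.10 times the starting volume |  |
| amber | 0.050 M (fed, over 2.0 h) | 0.046 M | run made earlier; the fed solution adds 0.10 times the starting volume |  |
| Sunday's | 0.050 M | 0.0300 M | everything together at the start, the whole solution of starting material included, so that from the start the volume is larger by 0.10 times the starting volume | 2.5 d |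
| Wednesday's | 0.050 M (fed, over 2.0 h) | 0.0500 M | the fed solution adds 0.10 times the starting volume | 2.5 d |

| run | time / d | target / % | isomer of the product / % |
|---|---|---|---|
| red | 0.208 | 2.4 | 5.9 |
| red | 0.417 | 4.9 | 14.3 |
| red | 0.625 | 5.8 | 19.1 |
| red | 1.25 | 7.3 | 23.8 |
| red | 2.50 | 7.6 | 24.6 |
| teal | 0.208 | 2.9 | 5.9 |
| teal | 0.625 | 6.0 | 18.1 |
| teal | 1.25 | 7.4 | 23.6 |
| teal | 1.67 | 6.9 | 24.7 |
| teal | 2.50 | 7.0 | 25.2 |
| amber | 0.208 | 2.4 | 5.6 |
| amber | 0.625 | 5.8 | 18.0 |
| amber | 1.25 | 6.8 | 22.7 |
| amber | 1.67 | 6.9 | 23.1 |
| amber | 2.50 | 6.8 | 23.0 |

(each reading ± 0.3 percentage points)

1. the flask that ends with the higher share of target in all that became target or isomer of the product, or "neither" when 2 percentage points or less lies between them (Sunday's / Wednesday's / neither)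
2. share of target in all that became target or isomer of the product, Sunday's
3. share of target in all that became target or isomer of the product, Wednesday's

- charges are per starting volume, the dose included; the dosed solution carries all of it

*What do you carry from these runs?*

A single number, 22.7%: the end share, or selectivity, meaning target as a fraction of target plus isomer of the product, pooled over those last readings.

*The ratio begins higher: 0.407 at 0.208 d in the red run. Could Sunday's charge at the start keep that?*

Count turnovers. By 0.417 d the red run holds 59.6% of its last total, so I take that as one turnover of product formation. The 2.5 d of Sunday's and Wednesday's flasks then holds 6.00 such turnovers, and the feed lasts 0.200 of one. The red ratio already reads 0.307 at 1.25 d, and both new flasks run twice that long.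

*Wednesday's impurity lies above the amber run's, and Sunday's below the teal run's. Isn't that the weak spot?*

Yes, it is an extrapolation. Within the runs, though, the shares at the last readings show no order with impurity: 21.7% at 0.037 M, 23.6% at 0.038 M, 22.8% at 0.046 M.

*Your answer?*

I put 22.7% for both flasks, so no gap beyond 2 percentage points.

The forecast says neither, with 24% (21.5% to 28.5%) for Sunday's and 22.8% (21% to 24.5%) for Wednesday's, remarking that the fall of both products with more impurity “suggests it removes a common precursor and leaves the split alone”.

The simulation gives 23.3% for Sunday's and 23.3% for Wednesday's, so neither leads, and my end share lies 0.60 points below both.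

    starting material ⇌ intermediate B (K = 0.680, k = 0.00160 min⁻¹)
    intermediate A → target (k = 9.60 × 10⁻⁴ min⁻¹)
    intermediate A → intermediate C (k = 0.00130 min⁻¹)
    intermediate C ⇌ intermediate D (K = 0.400, k = 9.80 × 10⁻⁴ min⁻¹)
    starting material → intermediate A (k = 0.00900 min⁻¹)
    target ⇌ isomer of the product (K = 3.30, k = 0.0330 min⁻¹)
    starting material + protic impurity → quenched substrate (k = 0.0980 M⁻¹ min⁻¹)

In Wednesday's flask, target and isomer of the product relax towards each other with a half-life of 0.269 h by this step alone, short against the 2.5 d of the run: 223 such half-lives, which is thermodynamic control of the split. The totals differ at the end, 34.1% in Sunday's flask against 29.8% in Wednesday's, while the share is the same.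

A neighbour flask, like Wednesday's but with 0.020 M of protic impurity: the end share gives 22.7%. The computed flask ends with 8.48% target and 28.0% isomer of the product, a share of 23.3%.

Readings and results stem from a simulated flask with constants of no real substance.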